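## Retrosynthetic overview
- No ring is built: the A/C chromanone, the B ring and the C2 (S) centre are bought together as natural (2S)-liquiritigenin (1).
- Only two bonds are made. The first is C8–I, from 1 with N-iodosuccinimide (2), giving aryl iodide 3.
- Key disconnection: the C8–C1″ aryl–geranyl bond, cut to 3 and (E)-geranyl acetate (4). It is formed by a visible-light Ni/photoredox reductive coupling, giving target 5.
- No protecting groups; both steps are neutral to weakly acidic, so the base-labile C2 centre is not exposed to ring-opening.

Assumption: natural (2S)-liquiritigenin from licorice, sold enantioenriched, is taken as the purchasable chiral starting material; its ee is checked by chiral HPLC on receipt.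

## Route

**Step 1**
Reactants: 1, (2S)-liquiritigenin [(2S)-7-hydroxy-2-(4-hydroxyphenyl)chroman-4-one]; 2, N-iodosuccinimide
Product: 3, (2S)-8-iodoliquiritigenin [(2S)-7-hydroxy-2-(4-hydroxyphenyl)-8-iodochroman-4-one]
Conditions: NIS (1.0 equiv), DMF, 0 °C → rt, dark; aq. Na2S2O3 quench; chromatography
Reagents that add atoms: N-iodosuccinimide (2), O=C1CCC(=O)N1I (iodine)
Why: Electrophilic aromatic iodination (SEAr) is expected to favour C8, which is ortho to both 7-OH and O1 (by analogy with 2-iodination of resorcinols and 8-iodination of 7-hydroxychromones and coumarins) and is more activated than the mono-oxygenated B ring; the selectivity over C6 is not established for this flavanone, so any 6-iodo isomer is removed by chromatography (3 shows H-5/H-6 as ortho doublets), and because no base is present the flavanone does not open to the chalcone, so C2 stays S with no new stereocentre.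

**Step 2**
Reactants: 3, (2S)-8-iodoliquiritigenin; 4, (E)-geranyl acetate
Product: 5, (2S)-7,4′-dihydroxy-8-geranylflavanone [(2S)-8-[(2E)-3,7-dimethylocta-2,6-dien-1-yl]-7-hydroxy-2-(4-hydroxyphenyl)chroman-4-one]
Conditions: 4 (2 equiv), NiBr2·dme (10 mol%), dtbbpy (12 mol%), 4CzIPN (2 mol%), Hantzsch ester (1.5 equiv), 2,6-lutidine (2 equiv), degassed DMA (0.1 M), 450 nm LEDs, 25 °C
Reagents that add atoms: (E)-geranyl acetate (4), CC(C)=CCC/C(C)=C/COC(C)=O (the C10 geranyl unit; acetate is lost)
Why: Proposed new method: a base-free, metal-reductant-free Ni/photoredox reductive aryl–allyl cross-electrophile coupling on an unprotected, base-sensitive ortho-iodophenol, in which 4CzIPN excited at 450 nm is reductively quenched by Hantzsch ester and its radical anion (about −1.2 V vs SCE) turns Ni(II) over to low-valent Ni, which adds to the C8–I bond and ionises the allylic acetate to an aryl–Ni–(η3-geranyl) species that reductively eliminates at the unhindered CH2 terminus; E geometry should survive because syn/anti exchange would need a tertiary σ-Ni at C3″, the flavanone is untouched because it does not absorb at 450 nm and lies out of reach of the catalyst (triplet about 70 vs about 60 kcal/mol; ketone reduction about −2.2 V), any Ni-mediated O-geranylation of the phenols is reversible, lutidine buffers the HI/AcOH by-products so the ortho-geranylphenol does not cyclise to a chroman and C2 is not epimerised, and the closest known reactions are Zn-mediated Ni-catalysed aryl halide/allylic acetate cross-electrophile coupling and Ni/photoredox aryl halide–alkyl halide reductive couplings with organic reductants.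

## Compound list
1 | (2S)-liquiritigenin, (2S)-7-hydroxy-2-(4-hydroxyphenyl)chroman-4-one | Oc1ccc2c(c1)O[C@H](c1ccc(O)cc1)CC2=O | starting material
2 | N-iodosuccinimide | O=C1CCC(=O)N1I | starting material (reagent)
3 | (2S)-7-hydroxy-2-(4-hydroxyphenyl)-8-iodochroman-4-one | Oc1ccc2c(c1I)O[C@H](c1ccc(O)cc1)CC2=O | intermediate
4 | (E)-geranyl acetate, (2E)-3,7-dimethylocta-2,6-dien-1-yl acetate | CC(C)=CCC/C(C)=C/COC(C)=O | starting material
5 | (2S)-7,4′-dihydroxy-8-geranylflavanone | CC(C)=CCC/C(C)=C/Cc1c(O)ccc2c1O[C@H](c1ccc(O)cc1)CC2=O | target

## Summary
Total step count: 2
Longest linear sequence: 2 steps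

Most likely to fail (the route has only two steps, so both are listed and the third entry is the supply of 1):

1. **Step 2 (proposed new coupling).** Risks are protodeiodination back to 1 (recoverable), slow oxidative addition at the di-ortho-substituted iodide, and partial E/Z or branched leakage. Fallback with known chemistry: Migita–Kosugi–Stille coupling of 3 with (E)-geranyltributylstannane (Pd2(dba)3/AsPh3 or Pd(PPh3)4, DMF, 60–70 °C, neutral), a known α-selective, geometry-retaining aryl–allyl coupling.
2. **Step 1 (C8 vs C6 iodination, over-iodination, B-ring iodination).** This is the least certain selectivity in the route. Fallback: drop the halide. Geranylate the more acidic 7-OH under Mitsunobu conditions (geraniol, PPh3, DIAD, THF, 0 °C), then move the geranyl group from O7 to C8 by the known montmorillonite K10/Florisil-promoted [1,3] O→C shift of aryl prenyl-type ethers. This sacrifices the photochemical step and may itself give C6/C8 mixtures.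
3. **Supply and optical purity of 1 (configurational integrity of C2).** Commercial liquiritigenin can be partly racemised by isolation under basic or hot conditions. Fallback: buy the natural 4′-O-β-D-glucoside liquiritin, whose blocked 4′-OH shuts down the quinone-methide racemisation path, and release 1 with β-glucosidase at pH 5 (the enzyme only removes glucose and does not set C2) before Step 1.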